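**Retrosynthetic overview**
1. Target 8 ⇐ 7 by one global hydrogenolysis: five O‑benzyl groups and four aryl bromines (positional blocking groups) leave under buffered, non‑acidic conditions that spare the para‑hydroxybenzylic alcohol.
2. 7 ⇐ 6 by closing the only ring made in the route, the five‑membered ring of the indane (Friedel–Crafts attack on a quinone methide, anti to the neighbouring aryl group).
3. 6 ⇐ meso 5 by the key C–O disconnection: a catalyst‑controlled, desymmetrising oxa‑1,6‑addition of benzyl alcohol to one of two enantiotopic quinone methides; this bond carries the future carbinol oxygen and fixes the absolute configuration.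
4. 5 ⇐ 4 by oxidative tail‑to‑tail (benzylic carbon to benzylic carbon) dimerisation of a 2,6‑dibromophenol stilbene; 4 ⇐ 2 + 3 (Horner–Wadsworth–Emmons); 2 ⇐ 1 (Arbuzov).
5. Ring order: no ring is formed before step 3; the indane ring closes at the end of step 3, after the C–O bond.

Assumption: the sense of induction of the new catalytic step is unproven; the phosphoric acid is defined as the enantiomer that delivers 6.

**Step 1**
Reactants: 1 3,5-bis(benzyloxy)benzyl bromide
Product: 2 diethyl [3,5-bis(benzyloxy)benzyl]phosphonate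
Conditions: P(OEt)3 (neat), 140 °C
Reagents that add atoms: triethyl phosphite, CCOP(OCC)OCC
Why: Michaelis–Arbuzov reaction of a primary benzylic bromide is clean and the volatile bromoethane distils out; no stereocentre is involved.

**Step 2**
Reactants: 2 diethyl [3,5-bis(benzyloxy)benzyl]phosphonate; 3 3,5-dibromo-4-hydroxybenzaldehyde
Product: 4 (E)-4-{2-[3,5-bis(benzyloxy)phenyl]ethenyl}-2,6-dibromophenol
Conditions: KOtBu (2.3 equiv), THF, 0 °C to rt; aq. HCl
Reagents that add atoms: none
Why: Horner–Wadsworth–Emmons olefination of a benzylic phosphonate anion gives the (E)-stilbene, the extra equivalent of base carrying the acidic bromophenol through as its phenoxide.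

**Step 3**
Reactants: 4 (E)-4-{2-[3,5-bis(benzyloxy)phenyl]ethenyl}-2,6-dibromophenol (2 equiv)
Product: 7 (1R,2S,3R)-4,6-bis(benzyloxy)-1-[(S)-benzyloxy(3,5-dibromo-4-hydroxyphenyl)methyl]-2-[3,5-bis(benzyloxy)phenyl]-3-(3,5-dibromo-4-hydroxyphenyl)-2,3-dihydro-1H-indene, via meso bis(quinone methide) 5 (not isolated), via benzyl ether quinone methide 6 (not isolated)
Conditions: Ag2O, 4 Å MS, CH2Cl2, 0 °C, dark, cold filtration; then BnOH (0.5 equiv per 4), 3,3'-bis(2,4,6-triisopropylphenyl)-1,1'-binaphthyl-2,2'-diyl hydrogen phosphate (5 mol %; whichever enantiomer leads to (2S,3R,4S)-6), PhMe, −60 °C; then Tf2NH (10 mol %), −78 °C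
Reagents that add atoms: benzyl alcohol, OCc1ccccc1
Why: Proposed new method: Ag2O oxidises the ortho‑blocked bromophenol to a phenoxyl radical that can pair only through the styryl β‑carbons, giving the meso bis(quinone methide) 5 beside its racemic diastereomer; the chiral phosphoric acid then binds one quinone methide carbonyl through P–OH and benzyl alcohol through P=O and delivers the oxygen to one face of one of the two enantiotopic exocyclic carbons (a desymmetrising oxa‑1,6‑conjugate addition, whose closest known relatives are chiral phosphoric acid catalysed 1,6‑additions of thiols, naphthols and enamides to tert‑butyl‑blocked para‑quinone methides), so the (S)‑configured C–O stereocentre is set under catalyst control and its position decides which half of the meso backbone cyclises, which fixes the two backbone centres as 2S,3R; Tf2NH finally protonates the remaining quinone methide for a 5‑exo Friedel–Crafts closure by the adjacent bis(benzyloxy)phenyl ring anti to the neighbouring aryl group (the acid‑induced cyclisation known for tert‑butyl‑blocked stilbene bis(quinone methides)), while the new ether, deactivated by two bromines, does not ionise.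

**Step 4**
Reactants: 7 (1R,2S,3R)-4,6-bis(benzyloxy)-1-[(S)-benzyloxy(3,5-dibromo-4-hydroxyphenyl)methyl]-2-[3,5-bis(benzyloxy)phenyl]-3-(3,5-dibromo-4-hydroxyphenyl)-2,3-dihydro-1H-indene
Product: 8 (1R,2S,3R)-2-(3,5-dihydroxyphenyl)-1-[(S)-hydroxy(4-hydroxyphenyl)methyl]-3-(4-hydroxyphenyl)-2,3-dihydro-1H-indene-4,6-diol (CNP0214825.2)
Conditions: H2 (1 atm), Pd/C (10 wt% Pd), NaOAc, THF/EtOAc, rt
Reagents that add atoms: none
Why: Catalytic hydrogenolysis removes the four aryl bromines and all five O‑benzyl groups (the alkyl benzyl ether breaks at the unsubstituted PhCH2–O bond) while NaOAc takes up HBr without deprotonating the bromophenol, so the benzylic C–O stereocentre is neither ionised nor epimerised and no other stereocentre is touched.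

**Compound list**
1 | 3,5-bis(benzyloxy)benzyl bromide | BrCc1cc(OCc2ccccc2)cc(OCc2ccccc2)c1 | starting material
2 | diethyl [3,5-bis(benzyloxy)benzyl]phosphonate | CCOP(=O)(OCC)Cc1cc(OCc2ccccc2)cc(OCc2ccccc2)c1 | intermediate
3 | 3,5-dibromo-4-hydroxybenzaldehyde | O=Cc1cc(Br)c(O)c(Br)c1 | starting material
4 | (E)-4-{2-[3,5-bis(benzyloxy)phenyl]ethenyl}-2,6-dibromophenol | Oc1c(Br)cc(/C=C/c2cc(OCc3ccccc3)cc(OCc3ccccc3)c2)cc1Br | intermediate
5 | meso-4,4'-[(2R,3S)-2,3-bis[3,5-bis(benzyloxy)phenyl]butane-1,4-diylidene]bis(2,6-dibromocyclohexa-2,5-dien-1-one) | O=C1C(Br)=CC(C=C1Br)=C[C@H](c1cc(OCc2ccccc2)cc(OCc2ccccc2)c1)[C@@H](C=C1C=C(Br)C(=O)C(Br)=C1)c1cc(OCc2ccccc2)cc(OCc2ccccc2)c1 | intermediate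
6 | 4-[(2S,3R,4S)-4-(benzyloxy)-2,3-bis[3,5-bis(benzyloxy)phenyl]-4-(3,5-dibromo-4-hydroxyphenyl)butylidene]-2,6-dibromocyclohexa-2,5-dien-1-one | O=C1C(Br)=CC(C=C1Br)=C[C@H](c1cc(OCc2ccccc2)cc(OCc2ccccc2)c1)[C@H](c1cc(OCc2ccccc2)cc(OCc2ccccc2)c1)[C@H](OCc1ccccc1)c1cc(Br)c(O)c(Br)c1 | intermediate
7 | (1R,2S,3R)-4,6-bis(benzyloxy)-1-[(S)-benzyloxy(3,5-dibromo-4-hydroxyphenyl)methyl]-2-[3,5-bis(benzyloxy)phenyl]-3-(3,5-dibromo-4-hydroxyphenyl)-2,3-dihydro-1H-indene (all-trans on the five-membered ring) | Oc1c(Br)cc([C@@H]2c3c(OCc4ccccc4)cc(OCc4ccccc4)cc3[C@H]([C@H](OCc3ccccc3)c3cc(Br)c(O)c(Br)c3)[C@H]2c2cc(OCc3ccccc3)cc(OCc3ccccc3)c2)cc1Br | intermediate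
8 | (1R,2S,3R)-2-(3,5-dihydroxyphenyl)-1-[(S)-hydroxy(4-hydroxyphenyl)methyl]-3-(4-hydroxyphenyl)-2,3-dihydro-1H-indene-4,6-diol | Oc1ccc([C@@H]2c3c(O)cc(O)cc3[C@H]([C@H](O)c3ccc(O)cc3)[C@H]2c2cc(O)cc(O)c2)cc1 | target

**Step count and risks**
Total steps: 4. Longest linear sequence: 4 (1 → 2 → 4 → 7 → 8).

Most likely to fail, first: step 3 (the new step). The bromine‑blocked phenol has not been dimerised this way, and the bis(quinone methide) is more electrophilic than its tert‑butyl analogues and must be handled cold and dry. Only the meso half of the dimer (about half of the material, if the pairing is unselective) can give 7; the racemic half ends as cis‑indane diastereomers that are removed by chromatography. The level of catalyst control in the alcohol addition is unknown. Fallback with known chemistry, setting out from 4 and coming back at 7: 4 is oxidised with Ag2O as before, the cold filtrate is treated with BF3·OEt2 at −78 °C (achiral acid‑induced Friedel–Crafts closure, as established for tert‑butyl‑blocked bis(quinone methides)), and the surviving quinone methide is quenched with benzyl alcohol. Chromatography gives racemic 7, that is 7 together with its mirror image, (1S,2R,3S)-4,6-bis(benzyloxy)-1-[(R)-benzyloxy(3,5-dibromo-4-hydroxyphenyl)methyl]-2-[3,5-bis(benzyloxy)phenyl]-3-(3,5-dibromo-4-hydroxyphenyl)-2,3-dihydro-1H-indene F1. The racemate is resolved by preparative HPLC on an amylose tris(3,5-dimethylphenylcarbamate) phase, and 7 rejoins the route at step 4.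

Second: step 4. Palladium may also cut the secondary benzylic C–O bond next to the electron‑rich ring, and while bromine is still on the ring the acidic phenol could expel the benzylic alkoxide if the medium becomes basic. Fallback, setting out from 7 and coming back at 8: the bromines are removed first under amine‑poisoned conditions that leave all benzyl ethers intact (H2, Pd/C, pyridine, EtOAc), giving (1R,2S,3R)-4,6-bis(benzyloxy)-1-[(S)-benzyloxy(4-hydroxyphenyl)methyl]-2-[3,5-bis(benzyloxy)phenyl]-3-(4-hydroxyphenyl)-2,3-dihydro-1H-indene F2. The benzyl groups are then cleaved without any metal surface by electron transfer from lithium 4,4'-di-tert-butylbiphenylide in THF at −78 °C, which fragments each PhCH2–O bond towards the oxygen anion, followed by NH4Cl, to give 8.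

Third: step 2. The aldehyde reacts as a phenoxide and is a sluggish electrophile, so conversion may stall. Fallback, setting out from 2 and coming back at 4: the anion of 2 (NaH, THF) is methylenated with paraformaldehyde to 1,3-bis(benzyloxy)-5-ethenylbenzene F3. This is joined to commercial 2,6-dibromo-4-iodophenol by a Mizoroki–Heck reaction that is selective for the C–I bond (Pd(OAc)2, P(o-tolyl)3, Et3N, DMF, 90 °C), giving 4 with the (E) geometry.

**Further compounds**
F1 | step 3 | (1S,2R,3S)-4,6-bis(benzyloxy)-1-[(R)-benzyloxy(3,5-dibromo-4-hydroxyphenyl)methyl]-2-[3,5-bis(benzyloxy)phenyl]-3-(3,5-dibromo-4-hydroxyphenyl)-2,3-dihydro-1H-indene (mirror image of 7) | Oc1c(Br)cc([C@H]2c3c(OCc4ccccc4)cc(OCc4ccccc4)cc3[C@@H]([C@@H](OCc3ccccc3)c3cc(Br)c(O)c(Br)c3)[C@@H]2c2cc(OCc3ccccc3)cc(OCc3ccccc3)c2)cc1Br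
F2 | step 4 | (1R,2S,3R)-4,6-bis(benzyloxy)-1-[(S)-benzyloxy(4-hydroxyphenyl)methyl]-2-[3,5-bis(benzyloxy)phenyl]-3-(4-hydroxyphenyl)-2,3-dihydro-1H-indene | Oc1ccc([C@@H]2c3c(OCc4ccccc4)cc(OCc4ccccc4)cc3[C@H]([C@H](OCc3ccccc3)c3ccc(O)cc3)[C@H]2c2cc(OCc3ccccc3)cc(OCc3ccccc3)c2)cc1
F3 | step 2 | 1,3-bis(benzyloxy)-5-ethenylbenzene | C=Cc1cc(OCc2ccccc2)cc(OCc2ccccc2)c1
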